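**Retrosynthetic overview**
- Rings A and B (C1–C12 half) are closed last, on the full C30 chain, by an acetylative epoxide → epoxonium → alkene cascade that also installs 3‑OAc and the equatorial 10‑OAc; only a silyl ether on O22 then has to be removed.
- C12–C13 is made by alkylating the α‑sulfonyl carbanion of the finished C13–C24 bicycle with diepoxyfarnesyl bromide, followed by reductive loss of the sulfone.
- Rings D and C (C13–C24 half) come from a silyl‑triflate epoxonium cascade of diepoxyfarnesyl phenyl sulfone. Cation capture would give the wrong (equatorial) 15‑oxygen, so C15 is set by exo‑methylene → ketone → equatorial methyl addition.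
- Both halves derive from one chiral block, (6S,7S,10S)‑diepoxyfarnesyl acetate, made by Shi epoxidation of farnesyl acetate.
- Ring order: D (oxepane) → C (cyclohexane) → A (oxepane) → B (cyclohexane).

Assumption: atoms of the C30 compounds are numbered as in squalene (C1–C12 half carries 3‑OAc, C13–C24 half carries 22‑OH), and (2E,6E)‑farnesyl acetate and the L‑fructose‑derived (ent‑)Shi ketone are bought as single isomers.

**Step 1**
Reactants: 1 (2E,6E)-farnesyl acetate
Product: 2 (2E,6S,7S,10S)-6,7:10,11-diepoxyfarnesyl acetate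
Conditions: ent-Shi ketone (0.6 equiv, in portions), KHSO5 (as 2KHSO5·KHSO4·K2SO4), K2CO3, Bu4NHSO4, MeCN/dimethoxymethane/aq. Na2B4O7 buffer (pH 10.5), 0 °C
Reagents that add atoms: potassium peroxymonosulfate, [K+].[O-]S(=O)(=O)OO
Why: Shi asymmetric epoxidation; the dioxirane of the L‑fructose‑derived ketone epoxidises the two electron‑rich trisubstituted alkenes through the spiro transition state to give the (6S,7S) and (10S) epoxides, while the 2,3‑alkene, deactivated by the allylic acetate, is kept as the later cyclisation terminator.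

**Step 2**
Reactants: 2 (2E,6S,7S,10S)-6,7:10,11-diepoxyfarnesyl acetate
Product: 3 (2E,6S,7S,10S)-6,7:10,11-diepoxyfarnesol
Conditions: K2CO3, MeOH, 0 °C
Reagents that add atoms: none
Why: Base‑catalysed transesterification (methanolysis) of the primary allylic acetate; the epoxides are inert to carbonate/methanol at 0 °C and no stereocentre is touched.

**Step 3**
Reactants: 3 (2E,6S,7S,10S)-6,7:10,11-diepoxyfarnesol
Product: 4 (2E,6S,7S,10S)-6,7:10,11-diepoxyfarnesyl bromide
Conditions: CBr4, PPh3, 2,6-lutidine (0.2 equiv), CH2Cl2, −20 → 0 °C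
Reagents that add atoms: carbon tetrabromide, BrC(Br)(Br)Br
Why: Appel bromination; bromide displaces the alkoxyphosphonium by SN2 at the primary allylic carbon without transposition or loss of the 2E geometry, and the buffered neutral medium spares the epoxides.

**Step 4**
Reactants: 4 (2E,6S,7S,10S)-6,7:10,11-diepoxyfarnesyl bromide
Product: 5 (2E,6S,7S,10S)-6,7:10,11-diepoxyfarnesyl phenyl sulfone
Conditions: PhSO2Na, DMF, 0 °C → rt
Reagents that add atoms: sodium benzenesulfinate, [Na+].[O-]S(=O)c1ccccc1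
Why: SN2 S‑alkylation of the sulfinate by the allylic bromide (no geometry change) gives the allylic sulfone that later supplies the stabilised C13 carbanion.

**Step 5**
Reactants: 5 (2E,6S,7S,10S)-6,7:10,11-diepoxyfarnesyl phenyl sulfone
Product: 6 (3S,5aS,6R,9aS)-3-(tert-butyldimethylsilyloxy)-2,2,5a-trimethyl-7-methylidene-6-[(phenylsulfonyl)methyl]decahydro-1-benzoxepine (rings D and C, trans-fused)
Conditions: TBSOTf (1.3 equiv), 2,6-di-tert-butyl-4-methylpyridine (2 equiv), CH2Cl2 (0.01 M), −78 °C; NaHCO3 quench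
Reagents that add atoms: tert-butyldimethylsilyl triflate, CC(C)(C)[Si](C)(C)OS(=O)(=O)C(F)(F)F
Why: Lewis‑acid‑promoted epoxonium (epoxy‑polyene) cascade mirroring the biosynthesis; the silylated terminal epoxide is opened at its tertiary carbon by the internal epoxide oxygen (ring D, O‑bearing C3 retained as S), the alkene attacks the tertiary epoxonium carbon with inversion through a chair transition state (ring C, trans fusion, sulfonylmethyl side chain equatorial, 6‑H anti to the 5a‑methyl), and the hindered base removes a methyl proton to give the exocyclic alkene.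

**Step 6**
Reactants: 6 (3S,5aS,6R,9aS)-3-(tert-butyldimethylsilyloxy)-2,2,5a-trimethyl-7-methylidene-6-[(phenylsulfonyl)methyl]decahydro-1-benzoxepine
Product: 8 (3S,5aS,6S,9aS)-3-(tert-butyldimethylsilyloxy)-2,2,5a-trimethyl-6-[(phenylsulfonyl)methyl]octahydro-1-benzoxepin-7(2H)-one, via ozonide 7 (not isolated)
Conditions: O3, CH2Cl2, −78 °C; then Me2S, −78 °C → rt
Reagents that add atoms: ozone, [O-][O+]=O
Why: Ozonolysis (Criegee mechanism) of the only alkene with reductive work‑up gives the nor‑ketone; the electron‑poor phenyl sulfone and the silyl ether are inert, and the equatorial C6 side chain is the thermodynamic epimer next to the ketone (the 6R → 6S change is a priority change only).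

**Step 7**
Reactants: 8 (3S,5aS,6S,9aS)-3-(tert-butyldimethylsilyloxy)-2,2,5a-trimethyl-6-[(phenylsulfonyl)methyl]octahydro-1-benzoxepin-7(2H)-one
Product: 9 (3S,5aS,6S,7R,9aS)-3-(tert-butyldimethylsilyloxy)-2,2,5a,7-tetramethyl-6-[(phenylsulfonyl)methyl]decahydro-1-benzoxepin-7-ol (7-OH axial, syn to the 5a-methyl)
Conditions: MeMgBr, CeCl3 (anhydrous), THF, −78 °C; then H2O
Reagents that add atoms: methylmagnesium bromide, C[Mg]Br
Why: Cerium‑mediated (Imamoto‑type) 1,2‑addition, weakly basic so that β‑elimination of sulfinate is avoided; methyl enters equatorially, anti to the syn‑axial 5a‑methyl that blocks the axial trajectory, so the new tertiary hydroxyl is axial (7R), the configuration required at C15.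

**Step 8**
Reactants: 9 (3S,5aS,6S,7R,9aS)-3-(tert-butyldimethylsilyloxy)-2,2,5a,7-tetramethyl-6-[(phenylsulfonyl)methyl]decahydro-1-benzoxepin-7-ol; 4 (2E,6S,7S,10S)-6,7:10,11-diepoxyfarnesyl bromide
Product: 12 C30 sulfone acetate: (3S,6S,7S)-2,3:6,7-diepoxy-(10E)-ene chain C1–C12 joined at C13 (bearing SO2Ph, both epimers) to the ring C/D bicycle (14S,15R,18S,19S,22S; 15-OAc axial, 22-OTBS), via dilithio sulfone 10 (not isolated), via lithium alkoxide 11 (not isolated)
Conditions: n-BuLi (2.1 equiv), THF, −78 °C; then 4, −78 → −20 °C; then Ac2O, DMAP (cat.), −20 °C → rt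
Reagents that add atoms: acetic anhydride, CC(=O)OC(C)=O
Why: α‑Sulfonyl carbanion alkylation (Julia‑type fragment coupling); the O,C‑dianion reacts at carbon by SN2 on the primary allylic bromide (2E geometry kept, epoxides untouched at low temperature) to make C12–C13, and the remaining hindered lithium alkoxide is then O‑acylated by Ac2O; the new sulfone‑bearing centre is erased in step 9.

**Step 9**
Reactants: 12 C30 sulfone acetate (C13 epimers)
Product: 13 (3S,6S,7S,10E,14S,15R,18S,19S,22S) C30 diepoxy-ene: 2,3:6,7-diepoxy-(10E)-ene chain C1–C13 attached to the ring C/D bicycle with 15-OAc (axial) and 22-OTBS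
Conditions: Na(Hg) (6% Na), Na2HPO4, MeOH/THF, −20 °C
Reagents that add atoms: none
Why: Reductive desulfonylation by electron transfer from sodium amalgam under phosphate buffering replaces C–S by C–H; the trisubstituted epoxides, the homoallylic alkene, the hindered tertiary acetate and the silyl ether are stable to these conditions.

**Step 10**
Reactants: 13 (3S,6S,7S,10E,14S,15R,18S,19S,22S) C30 diepoxy-ene with 15-OAc and 22-OTBS
Product: 14 22-O-tert-butyldimethylsilyl ether of the target (3S,6S,7S,10S,11S,14S,15R,18S,19S,22S; 3-OAc, 10-OAc equatorial, 15-OAc axial)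
Conditions: Ac2O (5 equiv), TMSOTf (0.2 equiv), 2,6-di-tert-butyl-4-methylpyridine (0.3 equiv), CH2Cl2 (0.01 M), −78 °C; Et3N quench
Reagents that add atoms: acetic anhydride, CC(=O)OC(C)=O
Why: Proposed new method: catalytic TMSOTf turns Ac2O into AcOTf and TMSOAc; AcOTf O‑acylates the 2,3‑epoxide, the 6,7‑epoxide oxygen opens it at C2 to give the bicyclic epoxonium ion (ring A, C3 retained), the 10E alkene attacks C6 with inversion through a chair transition state (ring B, trans fusion, C11 chain equatorial, 11‑H anti to the 6‑methyl), and TMSOAc captures the C10 cation on the open equatorial face anti to the new C6–C11 bond (the axial face is blocked by the syn‑axial 6‑methyl), regenerating TMSOTf so that one Ac2O is added across the cascade; no competing alkene is left in the molecule to intercept the cation; closest known reaction types are the silyl‑triflate‑promoted diepoxide–alkene oxa/carbacyclisation, the Lewis‑acid‑catalysed opening of epoxides by Ac2O to vicinal diacetates, and carboxylate‑terminated cation–olefin cyclisations.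

**Step 11**
Reactants: 14 22-O-tert-butyldimethylsilyl ether of the target
Product: 15 CNP0169816.2, (3S,6S,7S,10S,11S,14S,15R,18S,19S,22S)-3,10,15-triacetoxy bis(perhydro-1-benzoxepine) with free 22-OH
Conditions: HF·pyridine, pyridine/THF, 0 °C → rt
Reagents that add atoms: none
Why: Fluoride‑mediated desilylation; buffered HF·pyridine cleaves the secondary silyl ether while the secondary and the two tertiary acetates and both oxepanes are stable, and no stereocentre is touched.

**Compound list**
1 | (2E,6E)-farnesyl acetate | CC(=O)OC/C=C(\C)CC/C=C(\C)CCC=C(C)C | starting material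
2 | (2E,6S,7S,10S)-6,7:10,11-diepoxyfarnesyl acetate | CC1(C)O[C@H]1CC[C@]2(C)O[C@H]2CC/C(C)=C/COC(C)=O | intermediate
3 | (2E,6S,7S,10S)-6,7:10,11-diepoxyfarnesol | CC1(C)O[C@H]1CC[C@]2(C)O[C@H]2CC/C(C)=C/CO | intermediate
4 | (2E,6S,7S,10S)-6,7:10,11-diepoxyfarnesyl bromide | CC1(C)O[C@H]1CC[C@]2(C)O[C@H]2CC/C(C)=C/CBr | intermediate
5 | (2E,6S,7S,10S)-6,7:10,11-diepoxyfarnesyl phenyl sulfone | CC1(C)O[C@H]1CC[C@]2(C)O[C@H]2CC/C(C)=C/CS(=O)(=O)c1ccccc1 | intermediate
6 | (3S,5aS,6R,9aS)-3-(tert-butyldimethylsilyloxy)-2,2,5a-trimethyl-7-methylidene-6-[(phenylsulfonyl)methyl]decahydro-1-benzoxepine | O=S(=O)(c1ccccc1)C[C@H]2[C@]3(C)CC[C@H](O[Si](C)(C)C(C)(C)C)C(C)(C)O[C@H]3CCC2=C | intermediate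
7 | spiro-1,2,4-trioxolane (ozonide) of 6 at C7, both epimers at the spiro carbon | O=S(=O)(c1ccccc1)C[C@H]2[C@]3(C)CC[C@H](O[Si](C)(C)C(C)(C)C)C(C)(C)O[C@H]3CCC24OOCO4 | intermediate (not isolated)
8 | (3S,5aS,6S,9aS)-3-(tert-butyldimethylsilyloxy)-2,2,5a-trimethyl-6-[(phenylsulfonyl)methyl]octahydro-1-benzoxepin-7(2H)-one | O=S(=O)(c1ccccc1)C[C@H]2[C@]3(C)CC[C@H](O[Si](C)(C)C(C)(C)C)C(C)(C)O[C@H]3CCC2=O | intermediate
9 | (3S,5aS,6S,7R,9aS)-3-(tert-butyldimethylsilyloxy)-2,2,5a,7-tetramethyl-6-[(phenylsulfonyl)methyl]decahydro-1-benzoxepin-7-ol | O=S(=O)(c1ccccc1)C[C@H]2[C@]3(C)CC[C@H](O[Si](C)(C)C(C)(C)C)C(C)(C)O[C@H]3CC[C@@]2(C)O | intermediate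
10 | O,C-dilithio derivative of 9 (lithium 7-alkoxide and α-sulfonyl carbanion) | [Li]C(S(=O)(=O)c1ccccc1)[C@H]2[C@]3(C)CC[C@H](O[Si](C)(C)C(C)(C)C)C(C)(C)O[C@H]3CC[C@@]2(C)O[Li] | intermediate (not isolated)
11 | lithium 15-alkoxide of the C-alkylated C30 sulfone (C12–C13 bond made, C13 epimers) | CC1(C)O[C@H]1CC[C@]2(C)O[C@H]2CC/C(C)=C/CC(S(=O)(=O)c3ccccc3)[C@H]4[C@]5(C)CC[C@H](O[Si](C)(C)C(C)(C)C)C(C)(C)O[C@H]5CC[C@@]4(C)O[Li] | intermediate (not isolated)
12 | C30 sulfone acetate: 2,3:6,7-diepoxy-(10E)-ene chain, 13-SO2Ph (C13 epimers), ring C/D bicycle with 15-OAc and 22-OTBS | CC1(C)O[C@H]1CC[C@]2(C)O[C@H]2CC/C(C)=C/CC(S(=O)(=O)c3ccccc3)[C@H]4[C@]5(C)CC[C@H](O[Si](C)(C)C(C)(C)C)C(C)(C)O[C@H]5CC[C@@]4(C)OC(C)=O | intermediate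
13 | (3S,6S,7S,10E,14S,15R,18S,19S,22S) C30 diepoxy-ene with ring C/D bicycle, 15-OAc, 22-OTBS | CC1(C)O[C@H]1CC[C@]2(C)O[C@H]2CC/C(C)=C/CC[C@H]3[C@]4(C)CC[C@H](O[Si](C)(C)C(C)(C)C)C(C)(C)O[C@H]4CC[C@@]3(C)OC(C)=O | intermediate
14 | 22-O-tert-butyldimethylsilyl ether of the target | CC(=O)O[C@H]1CC[C@]2(C)[C@H](CC[C@](C)(OC(C)=O)[C@H]2CC[C@H]2[C@]3(C)CC[C@H](O[Si](C)(C)C(C)(C)C)C(C)(C)O[C@H]3CC[C@@]2(C)OC(C)=O)OC1(C)C | intermediate
15 | CNP0169816.2 (3S,6S,7S,10S,11S,14S,15R,18S,19S,22S) | CC(=O)O[C@H]1CC[C@]2(C)[C@H](CC[C@](C)(OC(C)=O)[C@H]2CC[C@H]2[C@]3(C)CC[C@H](O)C(C)(C)O[C@H]3CC[C@@]2(C)OC(C)=O)OC1(C)C | target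

**Step count**
Total steps: 11. Longest linear sequence: 11 (1 → 2 → 3 → 4 → 5 → 6 → 8 → 9 → 12 → 13 → 14 → 15; bromide 4 is also the second reactant of step 8).

**Three steps most likely to fail**

Step 10 (acetylative cascade). The C10 cation may lose a proton instead of being captured by acetate, and the 22‑silyl ether may be partly converted to acetate if the mixture warms. The fallback sets out from 13 and returns at 14. Compound 13 is cyclised under the established proton‑loss conditions (TMSOTf, 2,6-di-tert-butyl-4-methylpyridine, CH2Cl2, −78 °C) to the 3-O-trimethylsilyl 10(27)-exo-methylene tetracycle F1 (with its Δ9 isomer, which converges; a Δ10(11) isomer would have to be removed because hydrogen‑atom transfer would scramble C11). The alkene is then hydrated by hydrogen‑atom‑transfer (Mukaiyama) hydration (Mn(dpm)3, dpm = dipivaloylmethanate, PhSiH3, O2, i‑PrOH), and K2CO3/MeOH removes the trimethylsilyl group, giving the 3,10-diol with equatorial 10-OH F2; O2 adds to the tertiary radical anti to the syn‑axial 6‑methyl. Both hydroxyls are acetylated (Ac2O, DMAP, Et3N, 40 °C) to give 14.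

Step 5 (first cascade). The alkene is deactivated by the allylic sulfone, and proton loss may give the endocyclic isomer instead of the exo‑methylene that ozonolysis needs. The fallback sets out from 5 and returns at 6. The cascade is run as written and the crude alkene mixture, containing the endocyclic 7,8-ene isomer F3, is not separated. It is hydrated by the same hydrogen‑atom‑transfer method, which funnels the exo and 7,8‑ene isomers through one tertiary radical to the 7-epi tertiary alcohol with equatorial 7-OH F4. SOCl2/pyridine at −20 °C then dehydrates F4 by anti elimination; an equatorial leaving group has antiperiplanar hydrogens only on the methyl group, so the exocyclic alkene 6 is formed.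

Step 8 (hindered dianion coupling with in‑flask acetylation). The tertiary axial alkoxide may resist acylation, or the anhydride quench may complicate the coupling. The fallback sets out from 9 (with 4) and returns at 13, bypassing 12. The coupling is quenched with water to give the 15-hydroxy C30 sulfone F5. Na(Hg)/Na2HPO4 in MeOH removes the sulfone to give the 15-hydroxy C30 diepoxy-ene F6. The neutral tertiary alcohol is then acetylated under nucleophilic catalysis (Ac2O, DMAP, Et3N, 50 °C; the epoxides tolerate this), giving 13.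

**Further compounds**
F1 | step 10 | 3-O-trimethylsilyl 10(27)-exo-methylene tetracycle (15-OAc, 22-OTBS) | C[Si](C)(C)O[C@H]1CC[C@]2(C)[C@H](CCC(=C)[C@H]2CC[C@H]2[C@]3(C)CC[C@H](O[Si](C)(C)C(C)(C)C)C(C)(C)O[C@H]3CC[C@@]2(C)OC(C)=O)OC1(C)C
F2 | step 10 | 3,10-diol with equatorial 10-OH (15-OAc, 22-OTBS) | O[C@H]1CC[C@]2(C)[C@H](CC[C@](C)(O)[C@H]2CC[C@H]2[C@]3(C)CC[C@H](O[Si](C)(C)C(C)(C)C)C(C)(C)O[C@H]3CC[C@@]2(C)OC(C)=O)OC1(C)C
F3 | step 5 | endocyclic 7,8-ene isomer of 6 | O=S(=O)(c1ccccc1)C[C@H]2[C@]3(C)CC[C@H](O[Si](C)(C)C(C)(C)C)C(C)(C)O[C@H]3CC=C2C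
F4 | step 5 | 7-epi tertiary alcohol with equatorial 7-OH (7-epimer of 9) | O=S(=O)(c1ccccc1)C[C@H]2[C@]3(C)CC[C@H](O[Si](C)(C)C(C)(C)C)C(C)(C)O[C@H]3CC[C@]2(C)O
F5 | step 8 | 15-hydroxy C30 sulfone (C13 epimers) | CC1(C)O[C@H]1CC[C@]2(C)O[C@H]2CC/C(C)=C/CC(S(=O)(=O)c3ccccc3)[C@H]4[C@]5(C)CC[C@H](O[Si](C)(C)C(C)(C)C)C(C)(C)O[C@H]5CC[C@@]4(C)O
F6 | step 8 | 15-hydroxy C30 diepoxy-ene | CC1(C)O[C@H]1CC[C@]2(C)O[C@H]2CC/C(C)=C/CC[C@H]3[C@]4(C)CC[C@H](O[Si](C)(C)C(C)(C)C)C(C)(C)O[C@H]4CC[C@@]3(C)O
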